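The vessel is a closed, stirred flask at constant temperature, in which solid E dissolves to Q and L turns Q into X.

the same everywhere: E 0.017 M
- violet: L 0.028 mol%; run made earlier
- blue: L 0.044 mol%; run made earlier
- flask: L 0.02 mol%; time 8.0 h

| run | time / h | X / % | Q / % | E / % |
|---|---|---|---|---|
| violet | 1.33 | 11 | 0 | 83 |
| violet | 2.50 | 18 | 0 | 73 |
| violet | 4.00 | 30 | 1 | 60 |
| violet | 5.00 | 34 | 0 | 48 |
| violet | 6.00 | 42 | 1 | 42 |
| blue | 0.500 | 3 | 1 | 94 |
| blue | 1.00 | 8 | 2 | 93 |
| blue | 2.00 | 12 | 0 | 79 |
| blue | 3.00 | 22 | 0 | 68 |
| blue | 6.00 | 46 | 1 | 39 |

(each reading ± 2 percentage points)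

- E is a solid; its amount is given per volume of the solution
- the analysis behind the earlier runs scatters by 2 percentage points, standard deviation
- at the start none of E is in solution
- Q is what E becomes in solution
- Q means what is dissolved; the solid is not counted in it

- the X standing at 8.0 h, as a percentage of the E charged
- concentration of Q in solution at 8.0 h, in percent of saturation

My bench rule is a straight line: E falls at a steady pace, and X takes a fixed part of what has gone. At 6.00 h, the blue run had lost 1.05 times as much E as the violet run on 1.57 times the L, so I treat dissolving as the rate-limiting step. Pooling those last readings, X reads 73.9% of the E lost, and I take that share as the end state. The same readings give the emptying time, the time the solid needs to leave at this pace: 10.1 h. The line shows no clear bend as the solid shrinks, so I let this time scale with cE.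

I expect the rule to hold while time over emptying time stays below one, and beyond that border X should stand at the share. For this flask the ratio is 0.792, which gives X of 58.5%. Its L is 0.714 of the violet run's, outside the runs, so I carry the pace over on trust. The readings give no saturation value, so I commit to no number for Q.

The forecast puts X at 52% (43% to 60%) and Q at 25% of saturation (5% to 55%), holding that “dissolution of E mostly limits the process”. The flask gives X at 58.1% and Q at 9.68% of saturation.

    Q + L ⇌ Z (K = 2300 L mol⁻¹, k = 1200 L mol⁻¹ s⁻¹)
    X ⇌ J (K = 0.340, k = 1.40 × 10⁻⁴ s⁻¹)
    Z → L + X (k = 1.30 s⁻¹)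
    E ⇌ Q, rate k4*(cs4 - [Q]) while solid is left; crystals form when [Q] > cs4 (solubility = 1.80 mM, k = 2.80 × 10⁻⁴ s⁻¹)

At 8.00 h this flask still holds E at 22.8%, with X at 58.1% and J at 18.1%. The half-life of X by its forward passing into J is 1.4 h, short against the 8.0 h of the run. In the neighbour charged with 0.010 M of E at the same loading of L, the emptying time scales to 5.93 h, below 8.0 h, so the rule puts X at the share, 73.9%. The computed neighbour gives 74.8%, with 0% of E left.

All runs were generated by integration with constants of no real substance; scatter was added.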